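**Strategy.** Ring B, the 4'-methoxy-2',5'-benzoquinone carried by C2, is not made by oxidising an aryl group but is built de novo from an alkyne. Everything rests on the C1'–C2' bond: a thermal Moore ring expansion of a 4-alkynyl-4-hydroxy-3-methoxycyclobutenone, an isomer of the target whose alkyne (C1'≡C6') already sits on C2 of the finished (S)-chromanone. One neutral, reagent-free operation delivers the six-membered quinone, its oxidation level and the para alkyl/OMe pattern with H at C3' and C6'. It spares the oxidisable hexasubstituted ring A (free 5-OH) and the base-labile C2–O1 stereocentre. The precursor divides at C2–C1' into a 2-unsubstituted chromone and an ethynyl carbinol of methyl semisquarate.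

Key step: step 7

Assumption: the target is (2S). In step 6 the antipode of the axially chiral P,N ligand that sends the acetylide to the Re face of C2 is taken. Both antipodes are accessible, so the sense of induction is a choice and not a question of feasibility.

Ring B numbering: C1' (on C2), C2' (C=O), C3' (H), C4' (OMe), C5' (C=O), C6' (H).

Step 1
Reactants: 1 2',4',6'-trihydroxyacetophenone
Product: 2 2',4',6'-trihydroxy-3',5'-dimethylacetophenone
Conditions: MeI (2.1 equiv), NaOMe (2.1 equiv), MeOH, 0 °C to reflux
Reagents that add atoms: iodomethane, SMILES CI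
Why: C-alkylation of the ambident phloroglucinol anion, which in a protic solvent reacts with the soft electrophile MeI at the two free ring carbons C3' and C5' rather than at oxygen.

Step 2
Reactants: 2 2',4',6'-trihydroxy-3',5'-dimethylacetophenone
Product: 3 2',6'-dihydroxy-4'-methoxy-3',5'-dimethylacetophenone
Conditions: Me2SO4 (1.0 equiv), K2CO3 (1.05 equiv), acetone, rt to 40 °C
Reagents that add atoms: dimethyl sulfate, SMILES COS(=O)(=O)OC
Why: Williamson ether synthesis in which only the 4'-OH, para to the acyl group, most acidic and not chelated to the ketone, is ionised and methylated by the hard electrophile, while the two hydrogen-bonded ortho hydroxyls stay free.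

Step 3
Reactants: 3 2',6'-dihydroxy-4'-methoxy-3',5'-dimethylacetophenone
Product: 5 5-hydroxy-7-methoxy-6,8-dimethyl-4H-chromen-4-one, via enaminone 4 (not isolated)
Conditions: DMF-DMA (1.5 equiv), PhMe, 90 °C; then conc. HCl, CH2Cl2, 40 °C
Reagents that add atoms: N,N-dimethylformamide dimethyl acetal, SMILES COC(OC)N(C)C
Why: Enaminone chromone synthesis, in which condensation at the acetyl CH3 installs C2 and acid-promoted addition–elimination of an ortho OH expels dimethylamine, the two ortho hydroxyls of 3 being equivalent by symmetry so that a single chromone can form.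

Step 4
Reactants: 6 dimethyl squarate (3,4-dimethoxycyclobut-3-ene-1,2-dione)
Product: 8 3-methoxycyclobut-3-ene-1,2-dione (methyl semisquarate), via hydroxycyclobutenone 7 (not isolated)
Conditions: LiAlH(OtBu)3 (1.05 equiv), THF, −78 to −20 °C; then 6 M HCl, CH2Cl2, rt, short contact
Reagents that add atoms: none
Why: Standard squarate-to-semisquarate sequence, in which the bulky hydride stops after one 1,2-reduction and acid ionises the carbinol to an alkoxy-stabilised allyl cation that takes up water at the distal carbon and loses methanol to restore the dione.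

Step 5
Reactants: 8 3-methoxycyclobut-3-ene-1,2-dione
Product: 9 (±)-4-ethynyl-4-hydroxy-3-methoxycyclobut-2-en-1-one
Conditions: HC≡CMgBr (1.05 equiv), THF, −78 to −40 °C; sat. aq NH4Cl
Reagents that add atoms: ethynylmagnesium bromide, SMILES C#C[Mg]Br
Why: Grignard 1,2-addition to the more electrophilic carbonyl, the one next to C–OMe that is not part of the vinylogous ester, which places the carbinol carbon beside the methoxy-bearing carbon, the racemic carbinol centre being of no consequence because step 7 destroys it.

Step 6
Reactants: 5 5-hydroxy-7-methoxy-6,8-dimethyl-4H-chromen-4-one; 9 (±)-4-ethynyl-4-hydroxy-3-methoxycyclobut-2-en-1-one (1.5 equiv)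
Product: 13 (2S)-5-hydroxy-2-[(1-hydroxy-2-methoxy-4-oxocyclobut-2-en-1-yl)ethynyl]-7-methoxy-6,8-dimethylchroman-4-one (both carbinol epimers), via silyl ether 10 (not isolated), via benzopyrylium triflate 11 (not isolated), via tris-silyl adduct 12 (not isolated)
Conditions: (a) 9, TMSOTf, iPr2NEt, PhMe, 0 °C; (b) 5, TMSOTf (2.2 equiv), iPr2NEt, PhMe–CH2Cl2, 0 °C; (c) combine, CuI (10 mol %), StackPhos (11 mol %), iPr2NEt, −30 °C; (d) aq citric acid, THF, 0 °C
Reagents that add atoms: none
Why: Cu(I)-catalysed enantioselective conjugate alkynylation of a chromone through its 4-silyloxybenzopyrylium ion, in which TMSOTf turns 5 into the aromatic cation 11 and caps both hydroxyls, the ligand-bound copper acetylide of 10 attacks C2 on the Re face (O1 > C3 > H) under catalyst control to set (S)-C2, and mild acid then strips the three O–TMS groups without touching the vinylogous ester.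

Step 7
Reactants: 13 (2S)-5-hydroxy-2-[(1-hydroxy-2-methoxy-4-oxocyclobut-2-en-1-yl)ethynyl]-7-methoxy-6,8-dimethylchroman-4-one
Product: 16 2-[(2S)-5-hydroxy-7-methoxy-6,8-dimethyl-4-oxochroman-2-yl]-5-methoxy-1,4-benzoquinone (target), via enynylketene 14 (not isolated), via aryl-phenoxyl diradical 15 (not isolated)
Conditions: PhMe (0.02 M, degassed), 110 °C, dark
Reagents that add atoms: none
Why: Heating triggers conrotatory 4π electrocyclic opening of the cyclobutenone C2'–C5' bond, in which the donor OH rotates outward and the alkynyl group inward, so that the (Z)-enynylketene 14 forms in the only geometry able to cyclise. The ketene carbon C2' then bonds to the distal alkyne carbon C1' (Moore cyclisation, the ketene counterpart of the Myers–Saito cycloaromatisation, a formal 6-endo-dig closure of ring B) to give the aryl σ/phenoxyl diradical 15, and transfer of the C5'-OH hydrogen to C6' ends in the quinone. This is the established behaviour of 4-alkynyl-4-hydroxycyclobutenones. No stereocentre is created: the carbinol centre of 13 becomes the sp2 carbon C5', so both epimers converge on one product, and C2 is a spectator that meets no acid, base or oxidant. The selectivity needed is six- over five-membered closure (quinone versus alkylidenecyclopentenedione); it is secured by the sp3 carbon C2 on the alkyne terminus, which cannot stabilise the exocyclic vinyl radical of the five-ring path, and by the free OH, which supplies the hydrogen for C6'. The para alkyl/OMe regiochemistry is fixed beforehand, because C4'–OMe lies next to the carbinol carbon in 13.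

**Compound list**

1 | 2',4',6'-trihydroxyacetophenone | CC(=O)c1c(O)cc(O)cc1O | starting material
2 | 2',4',6'-trihydroxy-3',5'-dimethylacetophenone | CC(=O)c1c(O)c(C)c(O)c(C)c1O | intermediate
3 | 2',6'-dihydroxy-4'-methoxy-3',5'-dimethylacetophenone | CC(=O)c1c(O)c(C)c(OC)c(C)c1O | intermediate
4 | (E)-1-(2,6-dihydroxy-4-methoxy-3,5-dimethylphenyl)-3-(dimethylamino)prop-2-en-1-one | CN(C)/C=C/C(=O)c1c(O)c(C)c(OC)c(C)c1O | intermediate
5 | 5-hydroxy-7-methoxy-6,8-dimethyl-4H-chromen-4-one | COc1c(C)c(O)c2c(=O)ccoc2c1C | intermediate
6 | dimethyl squarate (3,4-dimethoxycyclobut-3-ene-1,2-dione) | COC1=C(OC)C(=O)C1=O | starting material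
7 | (±)-4-hydroxy-2,3-dimethoxycyclobut-2-en-1-one | COC1=C(OC)C(=O)C1O | intermediate
8 | 3-methoxycyclobut-3-ene-1,2-dione (methyl semisquarate) | COC1=CC(=O)C1=O | intermediate
9 | (±)-4-ethynyl-4-hydroxy-3-methoxycyclobut-2-en-1-one | COC1=CC(=O)C1(O)C#C | intermediate
10 | (±)-4-ethynyl-3-methoxy-4-(trimethylsilyloxy)cyclobut-2-en-1-one | COC1=CC(=O)C1(C#C)O[Si](C)(C)C | intermediate
11 | 7-methoxy-6,8-dimethyl-4,5-bis(trimethylsilyloxy)chromenylium triflate | COc1c(C)c(O[Si](C)(C)C)c2c(O[Si](C)(C)C)cc[o+]c2c1C.[O-]S(=O)(=O)C(F)(F)F | intermediate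
12 | (2S)-7-methoxy-2-{[2-methoxy-4-oxo-1-(trimethylsilyloxy)cyclobut-2-en-1-yl]ethynyl}-6,8-dimethyl-4,5-bis(trimethylsilyloxy)-2H-chromene (both carbinol epimers) | COC1=CC(=O)C1(O[Si](C)(C)C)C#C[C@@H]2C=C(O[Si](C)(C)C)c3c(O[Si](C)(C)C)c(C)c(OC)c(C)c3O2 | intermediate
13 | (2S)-5-hydroxy-2-[(1-hydroxy-2-methoxy-4-oxocyclobut-2-en-1-yl)ethynyl]-7-methoxy-6,8-dimethylchroman-4-one (both carbinol epimers) | COC1=CC(=O)C1(O)C#C[C@@H]2CC(=O)c3c(O)c(C)c(OC)c(C)c3O2 | intermediate
14 | (Z)-enynylketene, 4-hydroxy-3-methoxy-6-[(2S)-chromanon-2-yl]hexa-1,3-dien-5-yn-1-one | O=C=C/C(OC)=C(/O)C#C[C@@H]1CC(=O)c2c(O)c(C)c(OC)c(C)c2O1 | intermediate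
15 | aryl σ (C6')/phenoxyl (O on C2') diradical of ring B | COc1cc([O])c([C@@H]2CC(=O)c3c(O)c(C)c(OC)c(C)c3O2)[c]c1O | intermediate
16 | 2-[(2S)-5-hydroxy-7-methoxy-6,8-dimethyl-4-oxochroman-2-yl]-5-methoxy-1,4-benzoquinone | COC1=CC(=O)C([C@@H]2CC(=O)c3c(O)c(C)c(OC)c(C)c3O2)=CC1=O | target

Total step count: 7. Longest linear sequence: 5 (steps 1, 2, 3, 6, 7). Steps 4 and 5 form the second branch.

**Steps most likely to fail**

Step 7. The enynylketene may close to the five-membered ring instead of the six-membered one. Hydrogen transfer to C6' may be inefficient. Prolonged heating may erode C2 through reversible opening of the pyranone ring.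

The fallback gives up the de novo ring construction and brings ring B in as an intact arene. It sets out from chromone 5. Rh(I)/chiral diene-catalysed asymmetric 1,4-addition of 2,4,5-trimethoxyphenylboronic acid should give (2S)-5-hydroxy-7-methoxy-6,8-dimethyl-2-(2,4,5-trimethoxyphenyl)chroman-4-one F1. Oxidative demethylation of its para-related 2',5'-dimethoxy pair with ceric ammonium nitrate (MeCN–H2O, 0 °C) comes back to the route at target 16. Ring A is the less electron-rich arene there, because of its chelated carbonyl.

Step 6. The racemic propargylic centre of the alkyne may create matched and mismatched catalyst–acetylide pairs and lower the facial selectivity at C2. The cyclobutenone may also degrade under silyl triflate and amine.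

The fallback makes the C2–C1' bond with a simple achiral alkyne and forms the C6'–C5' bond afterwards.
- It sets out from 5, through the same cation 11, and runs the alkynylation with trimethylsilylacetylene. This should give (2S)-7-methoxy-6,8-dimethyl-4,5-bis(trimethylsilyloxy)-2-[(trimethylsilyl)ethynyl]-2H-chromene F2.
- Work-up hydrolyses this to (2S)-5-hydroxy-7-methoxy-6,8-dimethyl-2-[(trimethylsilyl)ethynyl]chroman-4-one F3.
- AcOH-buffered TBAF (THF, 0 °C) removes the C-silyl group to give (2S)-2-ethynyl-5-hydroxy-7-methoxy-6,8-dimethylchroman-4-one F4.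
- The alkynylzinc of that alkyne, formed with Me2Zn in toluene without enolising the ketone, should add 1,2 to the non-vinylogous carbonyl of 8. The fallback comes back to the route at 13.

Step 1. The ring may be over-alkylated to gem-dimethyl, dearomatised cyclohexadienones, and alkylation may also stop at the monomethyl stage.

The fallback replaces direct alkylation by aminomethylation and hydrogenolysis, which cannot place two carbons on one ring position. It sets out from 1. A double Mannich reaction (aq CH2O, Me2NH, EtOH, rt) should give 1-[3,5-bis(dimethylaminomethyl)-2,4,6-trihydroxyphenyl]ethanone F5. Hydrogenolysis of both benzylic C–N bonds (H2, Pd/C, MeOH–AcOH) comes back to the route at 2.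

**Further compounds**

F1 | step 7 | (2S)-5-hydroxy-7-methoxy-6,8-dimethyl-2-(2,4,5-trimethoxyphenyl)chroman-4-one | COc1cc(OC)c(OC)cc1[C@@H]2CC(=O)c3c(O)c(C)c(OC)c(C)c3O2
F2 | step 6 | (2S)-7-methoxy-6,8-dimethyl-4,5-bis(trimethylsilyloxy)-2-[(trimethylsilyl)ethynyl]-2H-chromene | C[Si](C)(C)C#C[C@@H]1C=C(O[Si](C)(C)C)c2c(O[Si](C)(C)C)c(C)c(OC)c(C)c2O1
F3 | step 6 | (2S)-5-hydroxy-7-methoxy-6,8-dimethyl-2-[(trimethylsilyl)ethynyl]chroman-4-one | C[Si](C)(C)C#C[C@@H]1CC(=O)c2c(O)c(C)c(OC)c(C)c2O1
F4 | step 6 | (2S)-2-ethynyl-5-hydroxy-7-methoxy-6,8-dimethylchroman-4-one | C#C[C@@H]1CC(=O)c2c(O)c(C)c(OC)c(C)c2O1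
F5 | step 1 | 1-[3,5-bis(dimethylaminomethyl)-2,4,6-trihydroxyphenyl]ethanone | CC(=O)c1c(O)c(CN(C)C)c(O)c(CN(C)C)c1O
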